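The readings stem from a simulated flask from invented constants, and the scatter is random.

Watch c(coupling partner) on this repeat as closely as c(substrate). Two chemists disagree about it.

all flasks: substrate 20 mM (fed, over 3.0 min)

| charge | coupling partner | remark | time |
|---|---|---|---|
| autumn | 50 mM | run made earlier |  |
| dawn | 79 mM | run made earlier |  |
| flask | 36.0 mM |  | 50 min |

| run | time / min | target / % | substrate / % |
|---|---|---|---|
| autumn | 4.00 | 22.4 | 76.7 |
| autumn | 10.0 | 54.4 | 44.9 |
| autumn | 20.0 | 78.3 | 20.8 |
| autumn | 30.0 | 88.9 | 10.3 |
| autumn | 40.0 | 94.6 | 5.0 |
| dawn | 3.00 | 20.6 | 79.3 |
| dawn | 6.00 | 50.6 | 49.3 |
| dawn | 12.0 | 78.0 | 20.7 |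
| dawn | 20.0 | 93.0 | 6.9 |
| dawn | 40.0 | 98.3 | 0.5 |

(readings scatter by 0.5 percentage points)

* which holds at 50 min: what has brought the reaction to rest, or that it has not come to rest (forward and back rates have come level / it is still moving / all of the substrate has reacted / the coupling partner has run out first)
* how much target there is at 50 min, in percent of the substrate charged

- the numbers in the tables scatter with a standard deviation of 0.5 percentage points
- the reaction counts as stopped when no species that holds the substrate changes by six tenths of a point or more over the second half of the time

Take the rate as k·c(substrate)·c(coupling partner), with one partner used per substrate. Then ln(c(coupling partner)/c(substrate)) climbs in a straight line, and its slope is k times the difference of the two. Autumn, from 10.0 min to 40.0 min, reads k = 0.00218 /mM/min. Dawn, from 6.00 min to 20.0 min, reads 0.00222 /mM/min at a different partner charge.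

The first chemist calls the partner excess enough for a pseudo-first-order view. The substrate then decays at the head rate k·c(coupling partner) = 0.0786 /min throughout. Counting the feed as arriving at its midpoint, the decay lasts 48.5 min, which leaves 2.21% substrate by this view.

The second chemist says the partner falls too, towards the excess of 16.0 mM. The end of the run therefore follows the tail rate, k times the excess of partner over substrate, which is 0.0350 /min. The head rate is about twice that.

I join the two ends with the straight line. At 50 min I reckon the ratio of partner to substrate at 9.80, so I reckon substrate at 9.09%. At 25.0 min the same line gives 25.9%, so by my reckoning the flask is still moving. Autumn's balance read 0.8 percentage points short at 30.0 min. Taking that off, I expect 90.1% target.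

The forecast gives 90.5% target, a little above mine, and says it is still moving, since “the substrate is still falling noticeably”.

The answer for the flask at 50.0 min reads: it is still moving, with 89.8% target and 8.99% substrate, more substrate than the first chemist's 2.21%.

    substrate → side product (k = 1.30 × 10⁻⁵ /s)
    coupling partner → decomposition product (k = 3.60 × 10⁻⁶ /s)
    substrate + coupling partner → target (k = 0.0360 /M/s)

In the flask at 10.5 min the substrate's half-life by target-making is 12 min, while the tail rate gives a half-life of 19.8 min, a longer one. In the flask at 50.0 min target-making still uses substrate 49 times as fast as the loss to side product. The first chemist's ground is the neighbour flask charged with 90 mM of partner, where head exceeds tail by a factor of 1.29 against 2.25 in the flask, and 77% of the partner remains. There the tail rate is 0.153 /min, the joined line gives 0.0468% substrate, and that neighbour holds 0.051%.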